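**Retrosynthetic overview**

1. The last operations are bis-sulfation of the hydroquinone (reached from its dimethyl ether through the quinone) and release of the anti-diol from an acetonide. Before that, the side chain is joined by an sp3–sp2 Negishi coupling of the bicyclic iodide 36 with the (E)-vinyl iodide 34, which comes from geraniol (asymmetric epoxidation, propyne extension, epoxide hydrolysis with inversion, carboalumination).
2. Ring B is cut across two bonds at once: the CH2–CH2 bond next to the ring fusion, and the bond from the ring-fusion sp2 carbon to the quaternary carbon that carries the arylmethyl group. This [3+3] cut gives the ring A 2-methylidenecyclohexanone 10 and the homoallylic bromide 19.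
3. Enabling feature: the tetrasubstituted C=C shared by rings A and B is the enol form of a ring A ketone, so the exocyclic enone of ring A acts as a 1,3-dielectrophile (CH2 terminus, then carbonyl carbon as enol triflate). Its ring B neighbour is a quaternary carbon with no hydrogen, whose methyl can be carried as an exocyclic methylene and released by hydride capture of a neopentylpalladium.
4. Ring order: the arene is bought; ring A is made first (Birch reduction, then asymmetric conjugate addition for its quaternary centre); ring B is closed last, in the key step. The CH(CH3) centre of ring B comes from methyl (S)-3-hydroxy-2-methylpropanoate and steers the adjacent quaternary centre.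

Key step: step 10

Assumption: the two aryl sulfate monoesters are written as free acids, as in the target; in practice they would be handled as sodium salts and brought to the acid form on a cation-exchange resin.

**Ring A fragment**

Step 1
Reactants: 1 2-(3-methoxyphenyl)ethanol
Product: 3 3-(2-hydroxyethyl)cyclohex-2-en-1-one, via dihydroanisole 2 (not isolated)
Conditions: Li, NH3 (l), t-BuOH, THF, −78 → −33 °C; then 2 M HCl, THF, rt
Reagents that add atoms: water (O)
Why: Birch reduction of the anisole ring gives the 1-methoxycyclohexa-1,4-diene, and acid hydrolysis of the enol ether with conjugation of the C=C should give the 3-substituted cyclohexenone.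

Step 2
Reactants: 3 3-(2-hydroxyethyl)cyclohex-2-en-1-one
Product: 4 3-{2-[(tert-butyldimethylsilyl)oxy]ethyl}cyclohex-2-en-1-one
Conditions: TBSCl, imidazole, DMF, rt
Reagents that add atoms: tert-butyldimethylsilyl chloride (CC(C)(C)[Si](C)(C)Cl)
Why: Routine silylation of the primary alcohol, which protects it from the organometallic steps that follow.

Step 3
Reactants: 4 3-{2-[(tert-butyldimethylsilyl)oxy]ethyl}cyclohex-2-en-1-one
Product: 6 (R)-3-{2-[(tert-butyldimethylsilyl)oxy]ethyl}-3-methylcyclohex-1-en-1-yl acetate, via aluminium enolate 5 (not isolated)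
Conditions: Me3Al, Cu(OTf)2 (2 mol%), BINOL-based bis(1-phenylethyl)amine phosphoramidite (4 mol%), Et2O, −30 °C; then Ac2O, −30 °C → rt
Reagents that add atoms: trimethylaluminium (C[Al](C)C); acetic anhydride (CC(=O)OC(C)=O)
Why: Copper-catalysed asymmetric conjugate addition of Me3Al to the β-substituted enone should set the ring A quaternary centre under ligand control (the ligand antipode that gives the R centre is used), and O-acetylation of the aluminium enolate stores the enolate regiochemistry.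

Step 4
Reactants: 6 (R)-3-{2-[(tert-butyldimethylsilyl)oxy]ethyl}-3-methylcyclohex-1-en-1-yl acetate
Product: 10 (R)-3-{2-[(tert-butyldimethylsilyl)oxy]ethyl}-3-methyl-2-methylidenecyclohexan-1-one, via lithium enolate 7 (not isolated), via Mannich base 8 (not isolated), via methiodide 9 (not isolated)
Conditions: MeLi (2.1 equiv), THF, 0 °C; Me2N=CH2+ I−, −78 °C → rt; MeI, rt; DBU, CH2Cl2, rt
Reagents that add atoms: N,N-dimethylmethyleneiminium iodide (C=[N+](C)C.[I-])
Why: Cleavage of the enol acetate gives the lithium enolate regiospecifically, and a Mannich reaction followed by quaternisation and E1cB elimination should place the exocyclic methylene between the carbonyl and the quaternary carbon.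

**Arylmethyl fragment**

Step 5
Reactants: 11 methyl (S)-3-hydroxy-2-methylpropanoate
Product: 12 methyl (S)-3-[(tert-butyldimethylsilyl)oxy]-2-methylpropanoate
Conditions: TBSCl, imidazole, CH2Cl2, rt
Reagents that add atoms: tert-butyldimethylsilyl chloride (CC(C)(C)[Si](C)(C)Cl)
Why: Routine silylation; the stereocentre is not involved.

Step 6
Reactants: 12 methyl (S)-3-[(tert-butyldimethylsilyl)oxy]-2-methylpropanoate
Product: 14 (R)-tert-butyldimethyl[(2-methylbut-3-yn-1-yl)oxy]silane, via aldehyde 13 (not isolated)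
Conditions: DIBAL-H, CH2Cl2, −78 °C; MeOH; then dimethyl (1-diazo-2-oxopropyl)phosphonate, K2CO3, MeOH, 0 °C → rt
Reagents that add atoms: dimethyl (1-diazo-2-oxopropyl)phosphonate (CC(=O)C(=[N+]=[N-])P(=O)(OC)OC)
Why: Half-reduction of the ester and one-flask Seyferth–Gilbert homologation under mild carbonate conditions should give the terminal alkyne without epimerising the α-stereocentre.

Step 7
Reactants: 14 (R)-tert-butyldimethyl[(2-methylbut-3-yn-1-yl)oxy]silane; 15 2-(bromomethyl)-1,4-dimethoxybenzene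
Product: 17 (R)-tert-butyl{[3-(2,5-dimethoxybenzyl)-2-methylbut-3-en-1-yl]oxy}dimethylsilane, via alkenylalane 16 (not isolated)
Conditions: DIBAL-H, NiCl2(dppp) (3 mol%), THF, 0 °C → rt; then 15, Pd(PPh3)4 (5 mol%), THF, 50 °C
Reagents that add atoms: none
Why: Nickel-catalysed hydroalumination puts aluminium on the internal alkyne carbon, and palladium-catalysed coupling of this branched alkenylalane with the benzylic bromide (Negishi coupling) should give the 1,1-disubstituted alkene without touching the adjacent stereocentre.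

Step 8
Reactants: 17 (R)-tert-butyl{[3-(2,5-dimethoxybenzyl)-2-methylbut-3-en-1-yl]oxy}dimethylsilane
Product: 18 (R)-3-(2,5-dimethoxybenzyl)-2-methylbut-3-en-1-ol
Conditions: Bu4NF, THF, rt
Reagents that add atoms: none
Why: Fluoride cleavage of the silyl ether; all other groups are inert.

Step 9
Reactants: 18 (R)-3-(2,5-dimethoxybenzyl)-2-methylbut-3-en-1-ol
Product: 19 2-[(3R)-4-bromo-3-methyl-2-methylidenebutyl]-1,4-dimethoxybenzene
Conditions: CBr4, PPh3, CH2Cl2, 0 °C
Reagents that add atoms: carbon tetrabromide (BrC(Br)(Br)Br)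
Why: Appel bromination of the primary alcohol under neutral conditions; the stereocentre is not involved.

**Key step**

Step 10
Reactants: 19 2-[(3R)-4-bromo-3-methyl-2-methylidenebutyl]-1,4-dimethoxybenzene; 10 (R)-3-{2-[(tert-butyldimethylsilyl)oxy]ethyl}-3-methyl-2-methylidenecyclohexan-1-one
Product: 23 2-{[(1R,2S,5R)-5-{2-[(tert-butyldimethylsilyl)oxy]ethyl}-1,2,5-trimethyl-1,2,3,4,5,6,7,8-octahydronaphthalen-1-yl]methyl}-1,4-dimethoxybenzene, via organomagnesium bromide 20 (not isolated), via magnesium enolate 21 (not isolated), via enol triflate 22 (not isolated)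
Conditions: 19, Mg, THF, rt, used at once; CuBr·SMe2 (10 mol%), THF, −78 °C, then 10; N-(5-chloropyridin-2-yl)bis(trifluoromethanesulfonyl)imide, DMPU, −78 → 0 °C; then Pd(OAc)2 (10 mol%), PPh3 (30 mol%), HCO2Na (added in portions), DMF, 70 °C
Reagents that add atoms: none
Why: Copper-catalysed 1,4-addition of the organomagnesium reagent to the exocyclic enone makes the CH2–CH2 bond and gives the enolate regiospecifically; O-triflation fixes it as the tetrasubstituted ring-fusion enol triflate; oxidative addition to zerovalent palladium, carbopalladation of the 1,1-disubstituted alkene and formate hydride capture of the neopentylpalladium (no β-hydrogen) then make the bond to the quaternary carbon and turn the exocyclic methylene into its methyl group. The closest known reaction types are conjugate addition with enolate triflation and the reductive Heck cyclisation with hydride capture. Ring B closes in the 6-exo-trig mode, since 7-endo closure would put palladium on the fully substituted alkene carbon. The new quaternary centre is controlled by the adjacent CH(CH3) centre: in the insertion transition state the tether carbon lies on the attacked alkene face, the C–H of the stereocentre eclipses the arylmethyl branch (least A(1,2) strain) and its methyl points away, so the new methyl ends pseudo-axial and cis to the existing pseudo-equatorial methyl, with the arylmethyl group trans, as in the target. The step needs 1,4- rather than 1,2-addition (copper catalysis, unhindered CH2 terminus), O- rather than C-triflation (triflimide reagent), and insertion before reduction of the alkenylpalladium (intramolecular exo attack on an unhindered alkene, slow formate supply); the ring A quaternary centre is remote and should not interfere.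

**Side-chain fragment**

Step 11
Reactants: 24 geraniol
Product: 25 [(2S,3S)-3-methyl-3-(4-methylpent-3-en-1-yl)oxiran-2-yl]methanol
Conditions: Ti(OiPr)4, L-(+)-diethyl tartrate, t-BuOOH, 4 Å sieves, CH2Cl2, −20 °C
Reagents that add atoms: tert-butyl hydroperoxide (CC(C)(C)OO)
Why: Sharpless asymmetric epoxidation oxidises only the allylic alkene, and the L-(+)-tartrate ligand should deliver oxygen to the face that gives the (2S,3S) epoxide.

Step 12
Reactants: 25 [(2S,3S)-3-methyl-3-(4-methylpent-3-en-1-yl)oxiran-2-yl]methanol; 26 1-(trimethylsilyl)propyne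
Product: 29 trimethyl{4-[(2S,3S)-3-methyl-3-(4-methylpent-3-en-1-yl)oxiran-2-yl]but-1-yn-1-yl}silane, via epoxy triflate 27 (not isolated), via lithiated silylpropyne 28 (not isolated)
Conditions: 25, n-BuLi, THF, −78 °C, then Tf2O; added to 28 (from 26, n-BuLi, THF, −78 → −20 °C), DMPU, −78 °C
Reagents that add atoms: none
Why: SN2 displacement of the primary triflate by the propargylic lithium reagent is much faster at −78 °C than opening of the trisubstituted epoxide, so the chain should be extended by three carbons with both epoxide centres intact.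

Step 13
Reactants: 29 trimethyl{4-[(2S,3S)-3-methyl-3-(4-methylpent-3-en-1-yl)oxiran-2-yl]but-1-yn-1-yl}silane
Product: 30 (5S,6R)-6,10-dimethyl-1-(trimethylsilyl)undec-9-en-1-yne-5,6-diol
Conditions: HClO4 (cat.), THF/H2O, 0 °C → rt
Reagents that add atoms: water (O)
Why: Acid-catalysed epoxide hydrolysis in which water attacks the tertiary carbon with inversion should give the anti-diol, the secondary centre keeping its oxygen and configuration.

Step 14
Reactants: 30 (5S,6R)-6,10-dimethyl-1-(trimethylsilyl)undec-9-en-1-yne-5,6-diol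
Product: 31 trimethyl{4-[(4S,5R)-2,2,5-trimethyl-5-(4-methylpent-3-en-1-yl)-1,3-dioxolan-4-yl]but-1-yn-1-yl}silane
Conditions: 2,2-dimethoxypropane, pyridinium p-toluenesulfonate (cat.), CH2Cl2, rt
Reagents that add atoms: 2,2-dimethoxypropane (COC(C)(C)OC)
Why: Acid-catalysed transacetalisation protects the 1,2-diol as its acetonide without change at either stereocentre.

Step 15
Reactants: 31 trimethyl{4-[(4S,5R)-2,2,5-trimethyl-5-(4-methylpent-3-en-1-yl)-1,3-dioxolan-4-yl]but-1-yn-1-yl}silane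
Product: 32 (4S,5R)-4-(but-3-yn-1-yl)-2,2,5-trimethyl-5-(4-methylpent-3-en-1-yl)-1,3-dioxolane
Conditions: K2CO3 (cat.), MeOH, rt
Reagents that add atoms: none
Why: Methanolysis of the alkynyl C–Si bond frees the terminal alkyne; the acetonide is stable to base.

Step 16
Reactants: 32 (4S,5R)-4-(but-3-yn-1-yl)-2,2,5-trimethyl-5-(4-methylpent-3-en-1-yl)-1,3-dioxolane
Product: 34 (4S,5R)-4-[(3E)-4-iodo-3-methylbut-3-en-1-yl]-2,2,5-trimethyl-5-(4-methylpent-3-en-1-yl)-1,3-dioxolane, via alkenylalane 33 (not isolated)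
Conditions: Me3Al, Cp2ZrCl2 (0.3 equiv), CH2Cl2, 0 °C → rt; then I2, THF, −30 °C
Reagents that add atoms: trimethylaluminium (C[Al](C)C); iodine (II)
Why: Zirconium-catalysed syn-carboalumination (Negishi carboalumination) puts methyl on the internal and aluminium on the terminal alkyne carbon, and iodinolysis with retention should give the (E)-trisubstituted vinyl iodide; the isolated trisubstituted alkene does not react.

**Fragment union and end game**

Step 17
Reactants: 23 2-{[(1R,2S,5R)-5-{2-[(tert-butyldimethylsilyl)oxy]ethyl}-1,2,5-trimethyl-1,2,3,4,5,6,7,8-octahydronaphthalen-1-yl]methyl}-1,4-dimethoxybenzene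
Product: 35 2-{(1R,5R,6S)-5-[(2,5-dimethoxyphenyl)methyl]-1,5,6-trimethyl-1,2,3,4,5,6,7,8-octahydronaphthalen-1-yl}ethan-1-ol
Conditions: Bu4NF, THF, rt
Reagents that add atoms: none
Why: Fluoride cleavage of the primary silyl ether; the tetrasubstituted alkene and aryl ethers are inert.

Step 18
Reactants: 35 2-{(1R,5R,6S)-5-[(2,5-dimethoxyphenyl)methyl]-1,5,6-trimethyl-1,2,3,4,5,6,7,8-octahydronaphthalen-1-yl}ethan-1-ol
Product: 36 2-{[(1R,2S,5R)-5-(2-iodoethyl)-1,2,5-trimethyl-1,2,3,4,5,6,7,8-octahydronaphthalen-1-yl]methyl}-1,4-dimethoxybenzene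
Conditions: I2, PPh3, imidazole, CH2Cl2, 0 °C → rt
Reagents that add atoms: iodine (II)
Why: Appel-type iodination of the primary alcohol under neutral conditions.

Step 19
Reactants: 36 2-{[(1R,2S,5R)-5-(2-iodoethyl)-1,2,5-trimethyl-1,2,3,4,5,6,7,8-octahydronaphthalen-1-yl]methyl}-1,4-dimethoxybenzene; 34 (4S,5R)-4-[(3E)-4-iodo-3-methylbut-3-en-1-yl]-2,2,5-trimethyl-5-(4-methylpent-3-en-1-yl)-1,3-dioxolane
Product: 38 (4S,5R)-4-{(3E)-6-[(1R,5R,6S)-5-(2,5-dimethoxybenzyl)-1,5,6-trimethyl-1,2,3,4,5,6,7,8-octahydronaphthalen-1-yl]-3-methylhex-3-en-1-yl}-2,2,5-trimethyl-5-(4-methylpent-3-en-1-yl)-1,3-dioxolane, via alkylzinc iodide 37 (not isolated)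
Conditions: 36, Zn dust, LiCl, THF, 40 °C; then 34, PdCl2(dppf) (5 mol%), THF, 50 °C
Reagents that add atoms: none
Why: Zinc insertion into the primary iodide and palladium-catalysed sp3–sp2 Negishi coupling with the vinyl iodide should join the fragments with retention of the (E) geometry; the acetonide and the other alkenes are inert to the organozinc.

Step 20
Reactants: 38 (4S,5R)-4-{(3E)-6-[(1R,5R,6S)-5-(2,5-dimethoxybenzyl)-1,5,6-trimethyl-1,2,3,4,5,6,7,8-octahydronaphthalen-1-yl]-3-methylhex-3-en-1-yl}-2,2,5-trimethyl-5-(4-methylpent-3-en-1-yl)-1,3-dioxolane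
Product: 40 2-{[(1R,2S,5R)-1,2,5-trimethyl-5-{(3E)-4-methyl-6-[(4S,5R)-2,2,5-trimethyl-5-(4-methylpent-3-en-1-yl)-1,3-dioxolan-4-yl]hex-3-en-1-yl}-1,2,3,4,5,6,7,8-octahydronaphthalen-1-yl]methyl}benzene-1,4-diol, via quinone 39 (not isolated)
Conditions: (NH4)2Ce(NO3)6, MeCN/H2O, 0 °C, short contact; then aq. Na2S2O4, Et2O, rt, under argon
Reagents that add atoms: water (O)
Why: Oxidative demethylation of the 1,4-dimethoxyarene gives the benzoquinone, which dithionite reduces to the hydroquinone; short contact at 0 °C should spare the acetonide and the alkenes.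

Step 21
Reactants: 40 the hydroquinone acetonide of step 20
Product: 41 2-{[(1R,2S,5R)-1,2,5-trimethyl-5-{(3E)-4-methyl-6-[(4S,5R)-2,2,5-trimethyl-5-(4-methylpent-3-en-1-yl)-1,3-dioxolan-4-yl]hex-3-en-1-yl}-1,2,3,4,5,6,7,8-octahydronaphthalen-1-yl]methyl}-1,4-phenylene bis(hydrogen sulfate)
Conditions: SO3·pyridine (excess), pyridine, rt
Reagents that add atoms: sulfur trioxide–pyridine complex ([O-]S(=O)(=O)[n+]1ccccc1)
Why: O-sulfation of both phenols with the SO3–amine complex; the diol is masked, so only the phenols can react.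

Step 22
Reactants: 41 the bis(hydrogen sulfate) acetonide of step 21
Product: 42 CNP0442769.2, 2-{[(1R,2S,5R)-5-[(3E,7S,8R)-7,8-dihydroxy-4,8,12-trimethyltrideca-3,11-dien-1-yl]-1,2,5-trimethyl-1,2,3,4,5,6,7,8-octahydronaphthalen-1-yl]methyl}-1,4-phenylene bis(hydrogen sulfate)
Conditions: AcOH/H2O (4:1), rt
Reagents that add atoms: none
Why: Mild acid hydrolysis of the acetonide frees the secondary–tertiary diol; aryl sulfate monoesters should survive dilute acetic acid at room temperature.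

**Compound list**

1 | 2-(3-methoxyphenyl)ethanol | COc1cccc(CCO)c1 | starting material
2 | 2-(5-methoxycyclohexa-1,4-dien-1-yl)ethanol | COC1=CCC=C(CCO)C1 | intermediate
3 | 3-(2-hydroxyethyl)cyclohex-2-en-1-one | O=C1C=C(CCO)CCC1 | intermediate
4 | 3-{2-[(tert-butyldimethylsilyl)oxy]ethyl}cyclohex-2-en-1-one | CC(C)(C)[Si](C)(C)OCCC1=CC(=O)CCC1 | intermediate
5 | dimethylaluminium (R)-3-{2-[(tert-butyldimethylsilyl)oxy]ethyl}-3-methylcyclohex-1-en-1-olate | CC(C)(C)[Si](C)(C)OCC[C@@]1(C)CCCC(O[Al](C)C)=C1 | intermediate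
6 | (R)-3-{2-[(tert-butyldimethylsilyl)oxy]ethyl}-3-methylcyclohex-1-en-1-yl acetate | CC(C)(C)[Si](C)(C)OCC[C@@]1(C)CCCC(OC(C)=O)=C1 | intermediate
7 | lithium (R)-3-{2-[(tert-butyldimethylsilyl)oxy]ethyl}-3-methylcyclohex-1-en-1-olate | CC(C)(C)[Si](C)(C)OCC[C@@]1(C)CCCC(O[Li])=C1 | intermediate
8 | (3R)-3-{2-[(tert-butyldimethylsilyl)oxy]ethyl}-2-[(dimethylamino)methyl]-3-methylcyclohexan-1-one (mixture at C-2) | CC(C)(C)[Si](C)(C)OCC[C@@]1(C)CCCC(=O)C1CN(C)C | intermediate
9 | trimethylammonium iodide of 8, {[(2R)-2-{2-[(tert-butyldimethylsilyl)oxy]ethyl}-2-methyl-6-oxocyclohexyl]methyl}trimethylammonium iodide | CC(C)(C)[Si](C)(C)OCC[C@@]1(C)CCCC(=O)C1C[N+](C)(C)C.[I-] | intermediate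
10 | (R)-3-{2-[(tert-butyldimethylsilyl)oxy]ethyl}-3-methyl-2-methylidenecyclohexan-1-one | CC(C)(C)[Si](C)(C)OCC[C@@]1(C)CCCC(=O)C1=C | intermediate
11 | methyl (S)-3-hydroxy-2-methylpropanoate | OC[C@H](C)C(=O)OC | starting material
12 | methyl (S)-3-[(tert-butyldimethylsilyl)oxy]-2-methylpropanoate | CC(C)(C)[Si](C)(C)OC[C@H](C)C(=O)OC | intermediate
13 | (S)-3-[(tert-butyldimethylsilyl)oxy]-2-methylpropanal | CC(C)(C)[Si](C)(C)OC[C@H](C)C=O | intermediate
14 | (R)-tert-butyldimethyl[(2-methylbut-3-yn-1-yl)oxy]silane | CC(C)(C)[Si](C)(C)OC[C@H](C)C#C | intermediate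
15 | 2-(bromomethyl)-1,4-dimethoxybenzene | COc1ccc(OC)c(CBr)c1 | starting material
16 | {(3S)-4-[(tert-butyldimethylsilyl)oxy]-3-methylbut-1-en-2-yl}bis(2-methylpropyl)aluminium | CC(C)(C)[Si](C)(C)OC[C@H](C)C(=C)[Al](CC(C)C)CC(C)C | intermediate
17 | (R)-tert-butyl{[3-(2,5-dimethoxybenzyl)-2-methylbut-3-en-1-yl]oxy}dimethylsilane | CC(C)(C)[Si](C)(C)OC[C@H](C)C(=C)Cc1cc(OC)ccc1OC | intermediate
18 | (R)-3-(2,5-dimethoxybenzyl)-2-methylbut-3-en-1-ol | OC[C@H](C)C(=C)Cc1cc(OC)ccc1OC | intermediate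
19 | 2-[(3R)-4-bromo-3-methyl-2-methylidenebutyl]-1,4-dimethoxybenzene | BrC[C@H](C)C(=C)Cc1cc(OC)ccc1OC | intermediate
20 | [(2R)-3-(2,5-dimethoxybenzyl)-2-methylbut-3-en-1-yl]magnesium bromide | Br[Mg]C[C@H](C)C(=C)Cc1cc(OC)ccc1OC | intermediate
21 | bromomagnesium (3R)-3-{2-[(tert-butyldimethylsilyl)oxy]ethyl}-2-[(3S)-4-(2,5-dimethoxybenzyl)-3-methylpent-4-en-1-yl]-3-methylcyclohex-1-en-1-olate | CC(C)(C)[Si](C)(C)OCC[C@@]1(C)CCCC(O[Mg]Br)=C1CC[C@H](C)C(=C)Cc1cc(OC)ccc1OC | intermediate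
22 | (3R)-3-{2-[(tert-butyldimethylsilyl)oxy]ethyl}-2-[(3S)-4-(2,5-dimethoxybenzyl)-3-methylpent-4-en-1-yl]-3-methylcyclohex-1-en-1-yl trifluoromethanesulfonate | CC(C)(C)[Si](C)(C)OCC[C@@]1(C)CCCC(OS(=O)(=O)C(F)(F)F)=C1CC[C@H](C)C(=C)Cc1cc(OC)ccc1OC | intermediate
23 | 2-{[(1R,2S,5R)-5-{2-[(tert-butyldimethylsilyl)oxy]ethyl}-1,2,5-trimethyl-1,2,3,4,5,6,7,8-octahydronaphthalen-1-yl]methyl}-1,4-dimethoxybenzene | CC(C)(C)[Si](C)(C)OCC[C@@]1(C)CCCC2=C1CC[C@H](C)[C@@]2(C)Cc1cc(OC)ccc1OC | intermediate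
24 | geraniol, (2E)-3,7-dimethylocta-2,6-dien-1-ol | CC(C)=CCC/C(C)=C/CO | starting material
25 | [(2S,3S)-3-methyl-3-(4-methylpent-3-en-1-yl)oxiran-2-yl]methanol | CC(C)=CCC[C@]1(C)O[C@H]1CO | intermediate
26 | 1-(trimethylsilyl)propyne | CC#C[Si](C)(C)C | starting material
27 | [(2S,3S)-3-methyl-3-(4-methylpent-3-en-1-yl)oxiran-2-yl]methyl trifluoromethanesulfonate | CC(C)=CCC[C@]1(C)O[C@H]1COS(=O)(=O)C(F)(F)F | intermediate
28 | [3-(trimethylsilyl)prop-2-yn-1-yl]lithium | [Li]CC#C[Si](C)(C)C | intermediate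
29 | trimethyl{4-[(2S,3S)-3-methyl-3-(4-methylpent-3-en-1-yl)oxiran-2-yl]but-1-yn-1-yl}silane | CC(C)=CCC[C@]1(C)O[C@H]1CCC#C[Si](C)(C)C | intermediate
30 | (5S,6R)-6,10-dimethyl-1-(trimethylsilyl)undec-9-en-1-yne-5,6-diol | CC(C)=CCC[C@@](C)(O)[C@@H](O)CCC#C[Si](C)(C)C | intermediate
31 | trimethyl{4-[(4S,5R)-2,2,5-trimethyl-5-(4-methylpent-3-en-1-yl)-1,3-dioxolan-4-yl]but-1-yn-1-yl}silane | CC(C)=CCC[C@@]1(C)OC(C)(C)O[C@H]1CCC#C[Si](C)(C)C | intermediate
32 | (4S,5R)-4-(but-3-yn-1-yl)-2,2,5-trimethyl-5-(4-methylpent-3-en-1-yl)-1,3-dioxolane | CC(C)=CCC[C@@]1(C)OC(C)(C)O[C@H]1CCC#C | intermediate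
33 | dimethyl{(1E)-2-methyl-4-[(4S,5R)-2,2,5-trimethyl-5-(4-methylpent-3-en-1-yl)-1,3-dioxolan-4-yl]but-1-en-1-yl}aluminium | CC(C)=CCC[C@@]1(C)OC(C)(C)O[C@H]1CC/C(C)=C/[Al](C)C | intermediate
34 | (4S,5R)-4-[(3E)-4-iodo-3-methylbut-3-en-1-yl]-2,2,5-trimethyl-5-(4-methylpent-3-en-1-yl)-1,3-dioxolane | CC(C)=CCC[C@@]1(C)OC(C)(C)O[C@H]1CC/C(C)=C/I | intermediate
35 | 2-{(1R,5R,6S)-5-[(2,5-dimethoxyphenyl)methyl]-1,5,6-trimethyl-1,2,3,4,5,6,7,8-octahydronaphthalen-1-yl}ethan-1-ol | OCC[C@@]1(C)CCCC2=C1CC[C@H](C)[C@@]2(C)Cc1cc(OC)ccc1OC | intermediate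
36 | 2-{[(1R,2S,5R)-5-(2-iodoethyl)-1,2,5-trimethyl-1,2,3,4,5,6,7,8-octahydronaphthalen-1-yl]methyl}-1,4-dimethoxybenzene | ICC[C@@]1(C)CCCC2=C1CC[C@H](C)[C@@]2(C)Cc1cc(OC)ccc1OC | intermediate
37 | (2-{(1R,5R,6S)-5-[(2,5-dimethoxyphenyl)methyl]-1,5,6-trimethyl-1,2,3,4,5,6,7,8-octahydronaphthalen-1-yl}ethyl)zinc iodide | I[Zn]CC[C@@]1(C)CCCC2=C1CC[C@H](C)[C@@]2(C)Cc1cc(OC)ccc1OC | intermediate
38 | (4S,5R)-4-{(3E)-6-[(1R,5R,6S)-5-(2,5-dimethoxybenzyl)-1,5,6-trimethyl-1,2,3,4,5,6,7,8-octahydronaphthalen-1-yl]-3-methylhex-3-en-1-yl}-2,2,5-trimethyl-5-(4-methylpent-3-en-1-yl)-1,3-dioxolane | CC(C)=CCC[C@@]1(C)OC(C)(C)O[C@H]1CC/C(C)=C/CC[C@@]2(C)CCCC3=C2CC[C@H](C)[C@@]3(C)Cc2cc(OC)ccc2OC | intermediate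
39 | 2-{[(1R,2S,5R)-1,2,5-trimethyl-5-{(3E)-4-methyl-6-[(4S,5R)-2,2,5-trimethyl-5-(4-methylpent-3-en-1-yl)-1,3-dioxolan-4-yl]hex-3-en-1-yl}-1,2,3,4,5,6,7,8-octahydronaphthalen-1-yl]methyl}cyclohexa-2,5-diene-1,4-dione | CC(C)=CCC[C@@]1(C)OC(C)(C)O[C@H]1CC/C(C)=C/CC[C@@]2(C)CCCC3=C2CC[C@H](C)[C@@]3(C)CC2=CC(=O)C=CC2=O | intermediate
40 | 2-{[(1R,2S,5R)-1,2,5-trimethyl-5-{(3E)-4-methyl-6-[(4S,5R)-2,2,5-trimethyl-5-(4-methylpent-3-en-1-yl)-1,3-dioxolan-4-yl]hex-3-en-1-yl}-1,2,3,4,5,6,7,8-octahydronaphthalen-1-yl]methyl}benzene-1,4-diol | CC(C)=CCC[C@@]1(C)OC(C)(C)O[C@H]1CC/C(C)=C/CC[C@@]2(C)CCCC3=C2CC[C@H](C)[C@@]3(C)Cc2cc(O)ccc2O | intermediate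
41 | 2-{[(1R,2S,5R)-1,2,5-trimethyl-5-{(3E)-4-methyl-6-[(4S,5R)-2,2,5-trimethyl-5-(4-methylpent-3-en-1-yl)-1,3-dioxolan-4-yl]hex-3-en-1-yl}-1,2,3,4,5,6,7,8-octahydronaphthalen-1-yl]methyl}-1,4-phenylene bis(hydrogen sulfate) | CC(C)=CCC[C@@]1(C)OC(C)(C)O[C@H]1CC/C(C)=C/CC[C@@]2(C)CCCC3=C2CC[C@H](C)[C@@]3(C)Cc2cc(OS(=O)(=O)O)ccc2OS(=O)(=O)O | intermediate
42 | CNP0442769.2, 2-{[(1R,2S,5R)-5-[(3E,7S,8R)-7,8-dihydroxy-4,8,12-trimethyltrideca-3,11-dien-1-yl]-1,2,5-trimethyl-1,2,3,4,5,6,7,8-octahydronaphthalen-1-yl]methyl}-1,4-phenylene bis(hydrogen sulfate) | CC(C)=CCC[C@@](C)(O)[C@@H](O)CC/C(C)=C/CC[C@@]1(C)CCCC2=C1CC[C@H](C)[C@@]2(C)Cc1cc(OS(=O)(=O)O)ccc1OS(=O)(=O)O | target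

**Step count and risks**

Total steps: 22. Longest linear sequence: 12 steps (from 11: steps 5–10 and 17–22).

Steps most likely to fail:

Step 10. The alkenylpalladium may be reduced by formate before it inserts; the neopentylpalladium may attack the ring-fusion alkene (3-exo) before hydride capture; or facial selection at the new quaternary centre may be too low. The fallback sets out from 19 and 10 and comes back at 23. The copper-catalysed addition of 20 to 10 is quenched with aqueous NH4Cl to give the ketone (3R)-3-{2-[(tert-butyldimethylsilyl)oxy]ethyl}-2-[(3S)-4-(2,5-dimethoxybenzyl)-3-methylpent-4-en-1-yl]-3-methylcyclohexan-1-one F1. Fe(acac)3 and PhSiH3 in EtOH at 60 °C then start a hydrogen-atom-transfer radical cyclisation: the tertiary radical formed from the 1,1-disubstituted alkene (which already carries the new methyl) adds 6-exo to the ketone carbonyl and gives the ring-fusion tertiary alcohol, 1-(2,5-dimethoxybenzyl)-5-{2-[(tert-butyldimethylsilyl)oxy]ethyl}-1,2,5-trimethyldecahydronaphthalen-8a-ol F2. Dehydration (SOCl2, pyridine, 0 °C, then TsOH to move the alkene to the tetrasubstituted position) gives 23.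

Step 20. The acetonide may be lost under the acidic aqueous cerium conditions, or the electron-rich alkenes may be oxidised. The fallback sets out from 38 and comes back at 40: NaSEt in DMF at 130 °C under argon removes both aryl methyl groups by SN2 attack at the methyl carbons and gives 40 directly after neutral work-up, without an oxidation step. No compound outside the list is made on this way (F0).

Step 22. The aryl sulfate groups may be lost by acid-promoted hydrolysis while the acetonide is cleaved. The fallback sets out from 38 and comes back at 42, changing the diol protection to a base-labile one before the arene is touched. AcOH/H2O on 38 gives the diol (3E,7S,8R)-1-[(1R,5R,6S)-5-(2,5-dimethoxybenzyl)-1,5,6-trimethyl-1,2,3,4,5,6,7,8-octahydronaphthalen-1-yl]-4,8,12-trimethyltrideca-3,11-diene-7,8-diol F3. 1,1'-Carbonyldiimidazole in toluene at 80 °C closes the cyclic carbonate F4. Oxidative demethylation as in step 20 gives the quinone carbonate F5 (not isolated) and, after dithionite, the hydroquinone carbonate F6. SO3·pyridine gives the bis(hydrogen sulfate) carbonate F7, and K2CO3 in MeOH removes the carbonate under basic conditions, which aryl sulfates tolerate, to give 42.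

**Further compounds**

F1 | step 10 | (3R)-3-{2-[(tert-butyldimethylsilyl)oxy]ethyl}-2-[(3S)-4-(2,5-dimethoxybenzyl)-3-methylpent-4-en-1-yl]-3-methylcyclohexan-1-one (mixture at C-2) | CC(C)(C)[Si](C)(C)OCC[C@@]1(C)CCCC(=O)C1CC[C@H](C)C(=C)Cc1cc(OC)ccc1OC
F2 | step 10 | (1R,2S,5R)-1-(2,5-dimethoxybenzyl)-5-{2-[(tert-butyldimethylsilyl)oxy]ethyl}-1,2,5-trimethyldecahydronaphthalen-8a-ol (ring-fusion centres not assigned) | CC(C)(C)[Si](C)(C)OCC[C@@]1(C)CCCC2(O)C1CC[C@H](C)[C@@]2(C)Cc1cc(OC)ccc1OC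
F0 | step 20 | none | none
F3 | step 22 | (3E,7S,8R)-1-[(1R,5R,6S)-5-(2,5-dimethoxybenzyl)-1,5,6-trimethyl-1,2,3,4,5,6,7,8-octahydronaphthalen-1-yl]-4,8,12-trimethyltrideca-3,11-diene-7,8-diol | CC(C)=CCC[C@@](C)(O)[C@@H](O)CC/C(C)=C/CC[C@@]1(C)CCCC2=C1CC[C@H](C)[C@@]2(C)Cc1cc(OC)ccc1OC
F4 | step 22 | (4S,5R)-4-{(3E)-6-[(1R,5R,6S)-5-(2,5-dimethoxybenzyl)-1,5,6-trimethyl-1,2,3,4,5,6,7,8-octahydronaphthalen-1-yl]-3-methylhex-3-en-1-yl}-5-methyl-5-(4-methylpent-3-en-1-yl)-1,3-dioxolan-2-one | CC(C)=CCC[C@@]1(C)OC(=O)O[C@H]1CC/C(C)=C/CC[C@@]2(C)CCCC3=C2CC[C@H](C)[C@@]3(C)Cc2cc(OC)ccc2OC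
F5 | step 22 | quinone carbonate, 2-{[(1R,2S,5R)-1,2,5-trimethyl-5-{(3E)-4-methyl-6-[(4S,5R)-5-methyl-5-(4-methylpent-3-en-1-yl)-2-oxo-1,3-dioxolan-4-yl]hex-3-en-1-yl}-1,2,3,4,5,6,7,8-octahydronaphthalen-1-yl]methyl}cyclohexa-2,5-diene-1,4-dione | CC(C)=CCC[C@@]1(C)OC(=O)O[C@H]1CC/C(C)=C/CC[C@@]2(C)CCCC3=C2CC[C@H](C)[C@@]3(C)CC2=CC(=O)C=CC2=O
F6 | step 22 | hydroquinone carbonate, (4S,5R)-4-{(3E)-6-[(1R,5R,6S)-5-(2,5-dihydroxybenzyl)-1,5,6-trimethyl-1,2,3,4,5,6,7,8-octahydronaphthalen-1-yl]-3-methylhex-3-en-1-yl}-5-methyl-5-(4-methylpent-3-en-1-yl)-1,3-dioxolan-2-one | CC(C)=CCC[C@@]1(C)OC(=O)O[C@H]1CC/C(C)=C/CC[C@@]2(C)CCCC3=C2CC[C@H](C)[C@@]3(C)Cc2cc(O)ccc2O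
F7 | step 22 | bis(hydrogen sulfate) carbonate, 2-{[(1R,2S,5R)-1,2,5-trimethyl-5-{(3E)-4-methyl-6-[(4S,5R)-5-methyl-5-(4-methylpent-3-en-1-yl)-2-oxo-1,3-dioxolan-4-yl]hex-3-en-1-yl}-1,2,3,4,5,6,7,8-octahydronaphthalen-1-yl]methyl}-1,4-phenylene bis(hydrogen sulfate) | CC(C)=CCC[C@@]1(C)OC(=O)O[C@H]1CC/C(C)=C/CC[C@@]2(C)CCCC3=C2CC[C@H](C)[C@@]3(C)Cc2cc(OS(=O)(=O)O)ccc2OS(=O)(=O)O
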